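The bond on which the route rests is C3–C4 of ring C. The C4 ketone beside the C3 carbinol is an acyloin, so ring C can be closed by a benzoin reaction. It joins the formyl carbon on ring A (future C4) to a second aldehyde carbon (future C3) held through C2 and O1. One chiral-carbene cyclisation should make that bond, close the pyranone ring and, by dynamic kinetic resolution of the labile C2 centre, set the 2,3-trans pair. Its precursor is a racemic dialdehyde, a 2-aryl-2-(2-formyl-3,5-dimethoxyphenoxy)acetaldehyde with the B-ring phenol benzylated. The C6 side chain follows by iodination next to the freed 5-OH, Suzuki coupling and asymmetric hydrogenation.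

Key step: step 6

Remark: in the catalyst-controlled steps 6 and 12 the sense of induction cannot be predicted for these new substrates, so the catalyst antipode is fixed in a first run and the mirror-image catalyst is used if the opposite series forms.

Step 1
Reactants: 1 DL-4-hydroxymandelic acid
Product: 2 benzyl (±)-2-[4-(benzyloxy)phenyl]-2-hydroxyacetate
Conditions: BnBr (2.2 equiv), K2CO3, DMF, rt
Reagents that add atoms: benzyl bromide, BrCc1ccccc1
Why: Carbonate-mediated O-alkylation (Williamson ether synthesis plus carboxylate alkylation) should benzylate the carboxylate and the phenoxide while the much less acidic secondary alcohol stays free.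

Step 2
Reactants: 2 benzyl (±)-2-[4-(benzyloxy)phenyl]-2-hydroxyacetate
Product: 3 benzyl (±)-2-[4-(benzyloxy)phenyl]-2-bromoacetate
Conditions: PBr3 (0.4 equiv), CH2Cl2, 0 °C
Reagents that add atoms: phosphorus tribromide, BrP(Br)Br
Why: Deoxybromination of an activated benzylic α-hydroxy ester through its phosphite ester is standard for mandelates, and the centre is racemic, so its stereochemical course does not matter.

Step 3
Reactants: 3 benzyl (±)-2-[4-(benzyloxy)phenyl]-2-bromoacetate; 4 2-hydroxy-4,6-dimethoxybenzaldehyde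
Product: 5 benzyl (±)-2-[4-(benzyloxy)phenyl]-2-(2-formyl-3,5-dimethoxyphenoxy)acetate
Conditions: K2CO3, DMF, rt
Reagents that add atoms: none
Why: Williamson ether synthesis of the phenoxide with a highly reactive benzylic α-bromo ester should proceed at room temperature, where the mild base does not yet drive the aldol closure of the product onto its own formyl group.

Step 4
Reactants: 5 benzyl (±)-2-[4-(benzyloxy)phenyl]-2-(2-formyl-3,5-dimethoxyphenoxy)acetate
Product: 6 (±)-2-[4-(benzyloxy)phenyl]-2-[2-(hydroxymethyl)-3,5-dimethoxyphenoxy]ethan-1-ol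
Conditions: LiAlH4, THF, 0 °C; Rochelle-salt work-up
Reagents that add atoms: none
Why: Hydride reduction takes the ester and the aryl aldehyde to the diol together, so no acetal is needed to tell the two carbonyl groups apart, and the basic work-up protects the acid-labile trialkoxybenzyl alcohol.

Step 5
Reactants: 6 (±)-2-[4-(benzyloxy)phenyl]-2-[2-(hydroxymethyl)-3,5-dimethoxyphenoxy]ethan-1-ol
Product: 7 (±)-2-[4-(benzyloxy)phenyl]-2-(2-formyl-3,5-dimethoxyphenoxy)acetaldehyde
Conditions: Dess–Martin periodinane (2.4 equiv), pyridine, CH2Cl2, 0 °C to rt; used at once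
Reagents that add atoms: none
Why: Pyridine-buffered Dess–Martin oxidation converts both primary alcohols to aldehydes under near-neutral conditions that should spare the ionisable benzylic alcohol and the enolisable α-aryloxy aldehyde.

Step 6
Reactants: 7 (±)-2-[4-(benzyloxy)phenyl]-2-(2-formyl-3,5-dimethoxyphenoxy)acetaldehyde (the 2R enantiomer reacts, the 2S enantiomer is fed back by enolisation)
Product: 8 (2R,3R)-2-[4-(benzyloxy)phenyl]-3-hydroxy-5,7-dimethoxychroman-4-one
Conditions: chiral aminoindanol-derived N-C6F5 triazolium tetrafluoroborate (15 mol%), i-Pr2NEt, toluene, −20 to 0 °C, Ar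
Reagents that add atoms: none
Why: Proposed new method: the triazolylidene adds to the A-ring formyl group, proton transfer gives the Breslow intermediate, and its nucleophilic carbon (C4) attacks the tethered aliphatic aldehyde (C3) before the carbene leaves, so C3–C4 and ring C form in one isomerisation. The closest known reaction type is the carbene-catalysed intramolecular crossed benzoin of 2-(2-oxoalkoxy)benzaldehydes to 3-hydroxychroman-4-ones, here with an aldehyde instead of a ketone as acceptor. Ring C closes in the 6-exo-trig mode through a chair-like transition state. C3 is set by the chiral catalyst, which exposes one face of the acyl-anion equivalent to the acceptor, and C2 by dynamic kinetic resolution, since the α-aryl-α-aryloxy aldehyde racemises through its enol under the amine base and only the 2R enantiomer can keep the aryl group equatorial and trans to the forming C3–O bond. The step needs the carbene to activate the aromatic and not the aliphatic aldehyde, because a Breslow intermediate next to the aryloxy group would expel the aryloxide and end as an aryl ester; the two ortho oxygen atoms of the A-ring aldehyde, which favour carbene adduct formation as in salicylaldehyde ethers, and the branched α-carbon of the aliphatic aldehyde, which retards enaminol formation there, are what should secure this. Weak base, low temperature and exclusion of air serve to hold back the 5-exo aldol closure, the retro-benzoin and base-induced opening of the product.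

Step 7
Reactants: 8 (2R,3R)-2-[4-(benzyloxy)phenyl]-3-hydroxy-5,7-dimethoxychroman-4-one
Product: 9 (2R,3R)-2-[4-(benzyloxy)phenyl]-3,5-dihydroxy-7-methoxychroman-4-one
Conditions: MgI2·OEt2 (3 equiv), toluene–Et2O, 60 °C; aq. NH4Cl
Reagents that add atoms: none
Why: Chelation-controlled demethylation, in which Mg(II) bridges the C4 carbonyl and the peri 5-methoxy oxygen and iodide removes that methyl group by SN2, should leave the unchelated 7-methoxy group and the benzyl ether, which boron halides would not spare.

Step 8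
Reactants: 9 (2R,3R)-2-[4-(benzyloxy)phenyl]-3,5-dihydroxy-7-methoxychroman-4-one
Product: 10 (2R,3R)-2-[4-(benzyloxy)phenyl]-3,5-dihydroxy-6-iodo-7-methoxychroman-4-one
Conditions: BnMe3N·ICl2 (1.05 equiv), CaCO3, CH2Cl2–MeOH, rt
Reagents that add atoms: benzyltrimethylammonium dichloroiodate, C[N+](C)(C)Cc1ccccc1.Cl[I-]Cl
Why: Electrophilic aromatic iodination of the trioxygenated A ring should go ortho to the hydrogen-bonded 5-OH (C6), the usual site in chelated 5-hydroxy-7-alkoxy chromanoids, while the benzyl-capped B ring is far less nucleophilic.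

Step 9
Reactants: 11 4'-(benzyloxy)acetophenone
Product: 13 1-[4-(benzyloxy)phenyl]vinyl trifluoromethanesulfonate, via potassium 1-[4-(benzyloxy)phenyl]ethenolate 12 (not isolated)
Conditions: KHMDS, THF, −78 °C; then PhNTf2, −78 to 0 °C
Reagents that add atoms: N-phenylbis(trifluoromethanesulfonimide), O=S(=O)(N(c1ccccc1)S(=O)(=O)C(F)(F)F)C(F)(F)F
Why: Enol triflate formation, in which the potassium enolate of the methyl ketone is O-sulfonylated by the mild triflyl donor.

Step 10
Reactants: 13 1-[4-(benzyloxy)phenyl]vinyl trifluoromethanesulfonate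
Product: 14 2-{1-[4-(benzyloxy)phenyl]vinyl}-4,4,5,5-tetramethyl-1,3,2-dioxaborolane
Conditions: B2pin2, PdCl2(PPh3)2 (3 mol%), PPh3, KOPh, toluene, 50 °C
Reagents that add atoms: bis(pinacolato)diboron, CC1(C)OB(OC1(C)C)B1OC(C)(C)C(C)(C)O1
Why: Miyaura borylation of an alkenyl triflate with the weak base potassium phenoxide gives the α-arylvinyl boronate without a competing Suzuki coupling.

Step 11
Reactants: 10 (2R,3R)-2-[4-(benzyloxy)phenyl]-3,5-dihydroxy-6-iodo-7-methoxychroman-4-one; 14 2-{1-[4-(benzyloxy)phenyl]vinyl}-4,4,5,5-tetramethyl-1,3,2-dioxaborolane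
Product: 15 (2R,3R)-2-[4-(benzyloxy)phenyl]-6-{1-[4-(benzyloxy)phenyl]vinyl}-3,5-dihydroxy-7-methoxychroman-4-one
Conditions: SPhos Pd G3 (5 mol%), K3PO4, THF–H2O, 40 °C, degassed
Reagents that add atoms: none
Why: Suzuki–Miyaura coupling with a bulky biarylphosphine should couple the di-ortho-substituted iodide at low temperature, and the mild phosphate base, with the B-ring phenol still benzylated, limits base-induced opening of the ketol ring.

Step 12
Reactants: 15 (2R,3R)-2-[4-(benzyloxy)phenyl]-6-{1-[4-(benzyloxy)phenyl]vinyl}-3,5-dihydroxy-7-methoxychroman-4-one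
Product: 16 (2R,3R)-2-[4-(benzyloxy)phenyl]-6-{(1R)-1-[4-(benzyloxy)phenyl]ethyl}-3,5-dihydroxy-7-methoxychroman-4-one
Conditions: [Ir(cod)(L*)]BArF (L* = chiral phosphinite–oxazoline, 2 mol%), H2 (50 bar), CH2Cl2, rt
Reagents that add atoms: none
Why: Iridium N,P-catalysed asymmetric hydrogenation of a 1,1-diarylethene should distinguish the twisted, di-ortho-substituted A-ring aryl from the coplanar 4-benzyloxyphenyl group and add H2 to one alkene face, setting the (1R) centre under catalyst control.

Step 13
Reactants: 16 (2R,3R)-2-[4-(benzyloxy)phenyl]-6-{(1R)-1-[4-(benzyloxy)phenyl]ethyl}-3,5-dihydroxy-7-methoxychroman-4-one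
Product: 17 (2R,3R)-3,5-dihydroxy-2-(4-hydroxyphenyl)-6-[(1R)-1-(4-hydroxyphenyl)ethyl]-7-methoxychroman-4-one
Conditions: H2 (1 atm), 10% Pd/C, EtOAc–MeOH, rt
Reagents that add atoms: none
Why: Catalytic hydrogenolysis of the two aryl benzyl ethers under neutral conditions is routinely tolerated by dihydroflavonols and should leave the ketol, the C2–O1 bond and the diarylmethine centre untouched.

Compound list
1 | DL-4-hydroxymandelic acid | OC(C(=O)O)c1ccc(O)cc1 | starting material
2 | benzyl (±)-2-[4-(benzyloxy)phenyl]-2-hydroxyacetate | OC(C(=O)OCc1ccccc1)c1ccc(OCc2ccccc2)cc1 | intermediate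
3 | benzyl (±)-2-[4-(benzyloxy)phenyl]-2-bromoacetate | BrC(C(=O)OCc1ccccc1)c1ccc(OCc2ccccc2)cc1 | intermediate
4 | 2-hydroxy-4,6-dimethoxybenzaldehyde | COc1cc(O)c(C=O)c(OC)c1 | starting material
5 | benzyl (±)-2-[4-(benzyloxy)phenyl]-2-(2-formyl-3,5-dimethoxyphenoxy)acetate | COc1cc(OC(C(=O)OCc2ccccc2)c2ccc(OCc3ccccc3)cc2)c(C=O)c(OC)c1 | intermediate
6 | (±)-2-[4-(benzyloxy)phenyl]-2-[2-(hydroxymethyl)-3,5-dimethoxyphenoxy]ethan-1-ol | COc1cc(OC(CO)c2ccc(OCc3ccccc3)cc2)c(CO)c(OC)c1 | intermediate
7 | (±)-2-[4-(benzyloxy)phenyl]-2-(2-formyl-3,5-dimethoxyphenoxy)acetaldehyde (C2 labile) | COc1cc(OC(C=O)c2ccc(OCc3ccccc3)cc2)c(C=O)c(OC)c1 | intermediate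
8 | (2R,3R)-2-[4-(benzyloxy)phenyl]-3-hydroxy-5,7-dimethoxychroman-4-one | COc1cc2c(c(OC)c1)C(=O)[C@H](O)[C@@H](c1ccc(OCc3ccccc3)cc1)O2 | intermediate
9 | (2R,3R)-2-[4-(benzyloxy)phenyl]-3,5-dihydroxy-7-methoxychroman-4-one | COc1cc2c(c(O)c1)C(=O)[C@H](O)[C@@H](c1ccc(OCc3ccccc3)cc1)O2 | intermediate
10 | (2R,3R)-2-[4-(benzyloxy)phenyl]-3,5-dihydroxy-6-iodo-7-methoxychroman-4-one | COc1cc2c(c(O)c1I)C(=O)[C@H](O)[C@@H](c1ccc(OCc3ccccc3)cc1)O2 | intermediate
11 | 4'-(benzyloxy)acetophenone | CC(=O)c1ccc(OCc2ccccc2)cc1 | starting material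
12 | potassium 1-[4-(benzyloxy)phenyl]ethenolate | [K+].[O-]C(=C)c1ccc(OCc2ccccc2)cc1 | intermediate
13 | 1-[4-(benzyloxy)phenyl]vinyl trifluoromethanesulfonate | C=C(OS(=O)(=O)C(F)(F)F)c1ccc(OCc2ccccc2)cc1 | intermediate
14 | 2-{1-[4-(benzyloxy)phenyl]vinyl}-4,4,5,5-tetramethyl-1,3,2-dioxaborolane | C=C(B1OC(C)(C)C(C)(C)O1)c1ccc(OCc2ccccc2)cc1 | intermediate
15 | (2R,3R)-2-[4-(benzyloxy)phenyl]-6-{1-[4-(benzyloxy)phenyl]vinyl}-3,5-dihydroxy-7-methoxychroman-4-one | COc1cc2c(c(O)c1C(=C)c1ccc(OCc3ccccc3)cc1)C(=O)[C@H](O)[C@@H](c1ccc(OCc3ccccc3)cc1)O2 | intermediate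
16 | (2R,3R)-2-[4-(benzyloxy)phenyl]-6-{(1R)-1-[4-(benzyloxy)phenyl]ethyl}-3,5-dihydroxy-7-methoxychroman-4-one | COc1cc2c(c(O)c1[C@H](C)c1ccc(OCc3ccccc3)cc1)C(=O)[C@H](O)[C@@H](c1ccc(OCc3ccccc3)cc1)O2 | intermediate
17 | (2R,3R)-3,5-dihydroxy-2-(4-hydroxyphenyl)-6-[(1R)-1-(4-hydroxyphenyl)ethyl]-7-methoxychroman-4-one | COc1cc2c(c(O)c1[C@H](C)c1ccc(O)cc1)C(=O)[C@H](O)[C@@H](c1ccc(O)cc1)O2 | target

Total step count: 13. Longest linear sequence: 11 steps (steps 1–8 and 11–13); steps 9 and 10 make the boronate in a side branch.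

Steps most likely to fail

Step 6 (Proposed new method). The carbene may engage the more electrophilic aliphatic aldehyde, after which loss of the α-aryloxide diverts the material into an internal redox esterification. The amine may also trigger the 5-exo aldol closure, and slow enolisation at C2 would lower the enantioselectivity. The fallback uses known chemistry and sets out from 4. The phenol is capped with MOMCl and i-Pr2NEt to give 2-(methoxymethoxy)-4,6-dimethoxybenzaldehyde F1. MeMgBr addition gives (±)-1-[2-(methoxymethoxy)-4,6-dimethoxyphenyl]ethan-1-ol F2, and Dess–Martin oxidation gives 1-[2-(methoxymethoxy)-4,6-dimethoxyphenyl]ethan-1-one F3. Claisen–Schmidt condensation with 4-(benzyloxy)benzaldehyde (KOH, EtOH) gives (E)-3-[4-(benzyloxy)phenyl]-1-[2-(methoxymethoxy)-4,6-dimethoxyphenyl]prop-2-en-1-one F4. Juliá–Colonna epoxidation (poly-L-leucine, urea–H2O2, DBU, THF) should give {(2R,3S)-3-[4-(benzyloxy)phenyl]oxiran-2-yl}[2-(methoxymethoxy)-4,6-dimethoxyphenyl]methanone F5. HCl in MeOH then removes the MOM group, and the freed phenol opens the epoxide at the benzylic carbon with inversion (6-endo). This rejoins the route at 8.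

Step 12. Facial selectivity may be poor if the catalyst does not tell the two aryl groups apart, or the chelating ketol may slow the iridium catalyst. The fallback sets out from 15 and gives up catalyst control. Hydrogenation over Pd/C (H2, EtOAc–MeOH) reduces the alkene and removes both benzyl groups in one operation. It gives the target together with its side-chain epimer (2R,3R)-3,5-dihydroxy-2-(4-hydroxyphenyl)-6-[(1S)-1-(4-hydroxyphenyl)ethyl]-7-methoxychroman-4-one F6. The two diastereomers are separated by preparative HPLC, which rejoins the route at 17.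

Step 11. Base-induced opening or epimerisation of the ketol ring, or protodeiodination at the crowded iodide, may outrun transmetalation. The fallback is a base-free Stille coupling that sets out from 13 and 10. Triflate 13 is stannylated with (Bu3Sn)2, Pd(PPh3)4 and LiCl in THF to give tributyl{1-[4-(benzyloxy)phenyl]vinyl}stannane F7. Coupling of F7 with iodide 10 (Pd2(dba)3, AsPh3, CuI, DMF, 50 °C) rejoins the route at 15.

Further compounds
F1 | step 6 | 2-(methoxymethoxy)-4,6-dimethoxybenzaldehyde | COCOc1cc(OC)cc(OC)c1C=O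
F2 | step 6 | (±)-1-[2-(methoxymethoxy)-4,6-dimethoxyphenyl]ethan-1-ol | COCOc1cc(OC)cc(OC)c1C(C)O
F3 | step 6 | 1-[2-(methoxymethoxy)-4,6-dimethoxyphenyl]ethan-1-one | COCOc1cc(OC)cc(OC)c1C(C)=O
F4 | step 6 | (E)-3-[4-(benzyloxy)phenyl]-1-[2-(methoxymethoxy)-4,6-dimethoxyphenyl]prop-2-en-1-one | COCOc1cc(OC)cc(OC)c1C(=O)/C=C/c1ccc(OCc2ccccc2)cc1
F5 | step 6 | {(2R,3S)-3-[4-(benzyloxy)phenyl]oxiran-2-yl}[2-(methoxymethoxy)-4,6-dimethoxyphenyl]methanone | COCOc1cc(OC)cc(OC)c1C(=O)[C@@H]1O[C@H]1c1ccc(OCc2ccccc2)cc1
F6 | step 12 | (2R,3R)-3,5-dihydroxy-2-(4-hydroxyphenyl)-6-[(1S)-1-(4-hydroxyphenyl)ethyl]-7-methoxychroman-4-one | COc1cc2c(c(O)c1[C@@H](C)c1ccc(O)cc1)C(=O)[C@H](O)[C@@H](c1ccc(O)cc1)O2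
F7 | step 11 | tributyl{1-[4-(benzyloxy)phenyl]vinyl}stannane | CCCC[Sn](CCCC)(CCCC)C(=C)c1ccc(OCc2ccccc2)cc1
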